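Easy one first: on Monday's flask, the very flask we are asked about, is the target still climbing at the last reading?

| setting | Monday's | flask |
|---|---|---|
| starting material | 0.20 M | 0.20 M |
| protic impurity | 0.010 M | 0.0100 M |
| remark | the very flask that is asked about, followed so far |  |
| time |  | 10 h |

Monday's run (percent of the starting material charged)

| time / h | target / % | starting material / % |
|---|---|---|
| 1.33 | 11.3 | 13.6 |
| 1.50 | 13.7 | 12.0 |
| 2.00 | 21.0 | 8.0 |
| 2.50 | 25.8 | 5.2 |
| 3.00 | 29.8 | 4.0 |

(each reading ± 0.5 percentage points)

- the moment within 10 h at which there is most target
- the amount of target, in percent of the starting material charged, at that time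

- the numbers in the tables scatter with a standard deviation of 0.5 percentage points

Yes, but more slowly. It gained 7.3 points from 1.50 h to 2.00 h, and 4 points in the equally long step from 2.50 h to 3.00 h, which is less.

What do you make of that? I assume the gain shrinks by a fixed fraction per unit time. The steps lie 1.00 h apart, which gives 0.602 /h, the fade constant (an apparent first-order constant): how fast the target's net gain dies away.

What is still to come? Summing the fading gain after 3.00 h gives 11 points more, so my ceiling is 41.2%. On this assumption, the distance below that ceiling shrinks at the fade constant.

Where is the weak spot? Each gain is a difference of two readings, each scattered by 0.5 points, so the constant is soft. The rule also has no turning point, so I commit to a ceiling and give no peak time.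

The forecast says 43% at 6 h, above my ceiling. It adds: “This is an extrapolation, so the uncertainty is wide.”

The simulation gives 34.9% at 4.77 h.

    starting material ⇌ intermediate A (K = 0.800, k = 0.0320 /min)
    starting material → intermediate B (k = 0.0230 /min)
    intermediate B → intermediate C (k = 0.0350 /min)
    intermediate C → target (k = 0.00950 /min)
    intermediate C ⇌ intermediate D (K = 1.10, k = 0.00570 /min)
    starting material + intermediate D → side product (k = 0.520 /M/min)
    target ⇌ isomer of the product (K = 7.30, k = 0.00290 /min)
    starting material + protic impurity → quenched substrate (k = 13.0 /M/min)

At 1.00 h the flask held 24.9% of intermediate C, which was turning into target. By 4.77 h intermediate C was down to 9.96%, while target had been turning into isomer of the product, which stood at 16.9%. For that moment the fade constant reckons the target in this flask at 37.3%, above the simulated best. For the same flask stopped at 4.0 h it gives 35.0% against 34.2%. The isomerisation ran on, and at 10.0 h the flask held 25.1% of target and 41.0% of isomer of the product.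

The data are simulated on assumed constants, and the scatter is random.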